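**Plan**

1. Numbering is that of the cembrane skeleton: ring C1–C14; C15(=C17H2)–C16(=O)–O–C12 on C1; ether O between C4 and C7; methyls C18 (on C4) and C20 (on C12); exo-methylene C19 on C8.
2. Cuts, last bond first: C16–O(C12) and C15–C16 (carbonylative lactonisation), C9–C10 (macrocyclisation of a β-keto ester onto an allylic chloride), C10–C11 (diazoacetate homologation), C1–C14 (lactone enolate alkylation), C1–C2 (ketone enolate alkylation), O–C7 (oxolane).
3. Enabling feature: C7 is at once an oxolane carbon and allylic to the exo-methylene carbon C8, so O–C7 can form when the C4 tertiary hydroxyl that (R)-linalool already carries captures a π-allyl built on C7, C8 and one CH2 branch of C8.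
4. Forward order: oxolane (step 3); γ-lactone C3–O–C15 as stereochemical relay (step 6); union with a C11–C14 piece from (R)-citramalic acid (step 10); 14-membered carbocycle closed at C9–C10 (step 17); seven-membered α-methylene lactone last (step 24).
5. Stereochemistry: C4 from (R)-linalool, C7 from the chiral palladium catalyst, C3 and C11 from Corey–Bakshi–Shibata reductions, C1 from anti alkylation of the γ-lactone (relayed from C3), C12 from (R)-citramalic acid.

Key step: step 3

The enantiomer of the diphosphine is chosen so that it is matched with the fixed C4 centre for the 7S (cis) ring; the working model for this ligand family does not settle this choice with certainty for a 2-methyl-substituted allyl unit.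

**Route**

Step 1
Reactants: 1 (R)-linalool
Product: 2 (2E,6R)-2,6-dimethylocta-2,7-diene-1,6-diol
Conditions: SeO2 (0.3 equiv), t-BuOOH (aq., 3 equiv), CH2Cl2, rt
Reagents that add atoms: tert-butyl hydroperoxide, CC(C)(C)OO; selenium dioxide (oxygen relay), O=[Se]=O
Why: Riley-type allylic oxidation (ene reaction, then [2,3]-shift) is known to hydroxylate the E-methyl group of a trisubstituted alkene selectively and leaves the vinyl carbinol and C4 untouched.

Step 2
Reactants: 2 (2E,6R)-2,6-dimethylocta-2,7-diene-1,6-diol; 3 methyl chloroformate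
Product: 4 methyl (2E,6R)-6-hydroxy-2,6-dimethylocta-2,7-dien-1-yl carbonate
Conditions: ClCO2Me, pyridine, CH2Cl2, 0 °C
Reagents that add atoms: methyl chloroformate, COC(=O)Cl
Why: Acylation of an unhindered primary allylic alcohol is far faster than that of the tertiary C4 hydroxyl, so only the primary carbonate should form.

Step 3
Reactants: 4 methyl (2E,6R)-6-hydroxy-2,6-dimethylocta-2,7-dien-1-yl carbonate
Product: 5 (2R,5S)-2-ethenyl-2-methyl-5-(prop-1-en-2-yl)oxolane
Conditions: Pd2(dba)3·CHCl3 (2.5 mol %), N,N'-(trans-cyclohexane-1,2-diyl)bis[2-(diphenylphosphino)benzamide] (7.5 mol %, enantiomer giving the drawn configuration at C7), CH2Cl2, 0 °C → rt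
Reagents that add atoms: none
Why: Zerovalent palladium ionises the primary allylic carbonate with loss of CO2 and methoxide to a cationic π-allyl complex over C7, C8 and the former carbonate carbon (the later C9), and the methoxide deprotonates the C4 hydroxyl. The closest known reaction is the asymmetric Tsuji–Trost O-alkylation (cycloetherification) that closes 2-alkenyl oxolanes. The oxolane closes 5-exo by attack of the C4 alkoxide on C7 anti to palladium; attack at the CH2 terminus would need a seven-membered ring. C7 is set by the chiral diphosphine, which selects between the two π-allyl faces that interconvert by π–σ–π isomerisation through the unsubstituted terminus, while C4 is carried over from (R)-linalool. The step needs attack at C7 and not at the CH2 terminus, which ring size secures, and the isopropenyl group cis to the vinyl group (7S), which catalyst control over the fixed C4 centre should secure; the alkene ends in the isopropenyl group.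

Step 4
Reactants: 5 (2R,5S)-2-ethenyl-2-methyl-5-(prop-1-en-2-yl)oxolane
Product: 6 1-[(2R,5S)-2-methyl-5-(prop-1-en-2-yl)oxolan-2-yl]ethan-1-one
Conditions: PdCl2[2-(4,5-dihydrooxazol-2-yl)quinoline] (5 mol %), AgSbF6 (12 mol %), t-BuOOH (aq.), CH2Cl2, 0 °C → rt
Reagents that add atoms: tert-butyl hydroperoxide, CC(C)(C)OO
Why: Tsuji–Wacker oxidation in its hydroperoxide variant accepts only the monosubstituted vinyl group (the 1,1-disubstituted isopropenyl group is inert), and the cationic quinoline–oxazoline complex of divalent palladium is the catalyst type that directs oxygen to the internal carbon (C3) of allylic ethers.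

Step 5
Reactants: 6 1-[(2R,5S)-2-methyl-5-(prop-1-en-2-yl)oxolan-2-yl]ethan-1-one; 7 ethyl bromoacetate
Product: 9 ethyl 4-[(2R,5S)-2-methyl-5-(prop-1-en-2-yl)oxolan-2-yl]-4-oxobutanoate, via lithium enolate 8 (not isolated)
Conditions: LiN(iPr)2, THF, −78 °C; then BrCH2CO2Et, DMPU, −78 → −20 °C
Reagents that add atoms: ethyl bromoacetate (7), CCOC(=O)CBr
Why: Ketone enolate alkylation (SN2): C4 is quaternary, so only the C2 methyl can enolise, and the α-bromo ester is a reactive electrophile that brings in C1 and C15.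

Step 6
Reactants: 9 ethyl 4-[(2R,5S)-2-methyl-5-(prop-1-en-2-yl)oxolan-2-yl]-4-oxobutanoate
Product: 11 (5S)-5-[(2R,5S)-2-methyl-5-(prop-1-en-2-yl)oxolan-2-yl]oxolan-2-one, via hydroxy ester 10 (not isolated)
Conditions: (R)-1-methyl-3,3-diphenyltetrahydro-1H,3H-pyrrolo[1,2-c][1,3,2]oxazaborole [(R)-Me-CBS] (20 mol %), catecholborane, toluene, −78 → −40 °C; then pyridinium p-toluenesulfonate (cat.), toluene, 60 °C
Reagents that add atoms: none
Why: Corey–Bakshi–Shibata reduction treats the quaternary C4 as the large and the CH2 chain as the small group, so the (R)-catalyst should give 3S under reagent control; catecholborane spares the alkene, and the γ-hydroxy ester lactonises under mild acid.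

Step 7
Reactants: 12 (R)-citramalic acid
Product: 13 (2R)-2-methylbutane-1,2,4-triol
Conditions: BH3·SMe2, B(OMe)3, THF, 0 °C → rt; MeOH
Reagents that add atoms: none
Why: Borane reduces both carboxylic acids of a hydroxy diacid to primary alcohols (as known for malic acid) without touching the quaternary carbinol centre that becomes C12.

Step 8
Reactants: 13 (2R)-2-methylbutane-1,2,4-triol
Product: 14 2-[(4R)-2,2,4-trimethyl-1,3-dioxolan-4-yl]ethan-1-ol
Conditions: 2,2-dimethoxypropane, TsOH·H2O (cat.), acetone, rt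
Reagents that add atoms: 2,2-dimethoxypropane, COC(C)(C)OC
Why: Acetonide formation under equilibrating conditions favours the five-membered dioxolane of the 1,2-diol over the six-membered dioxane, which leaves the C14 hydroxyl free.

Step 9
Reactants: 14 2-[(4R)-2,2,4-trimethyl-1,3-dioxolan-4-yl]ethan-1-ol
Product: 15 (4R)-4-(2-iodoethyl)-2,2,4-trimethyl-1,3-dioxolane
Conditions: I2, PPh3, imidazole, CH2Cl2, 0 °C → rt
Reagents that add atoms: iodine, II
Why: Appel-type iodination converts a primary alcohol to the iodide through an alkoxyphosphonium ion under conditions that an acetonide tolerates.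

Step 10
Reactants: 11 (5S)-5-[(2R,5S)-2-methyl-5-(prop-1-en-2-yl)oxolan-2-yl]oxolan-2-one; 15 (4R)-4-(2-iodoethyl)-2,2,4-trimethyl-1,3-dioxolane
Product: 17 (3R,5S)-5-[(2R,5S)-2-methyl-5-(prop-1-en-2-yl)oxolan-2-yl]-3-{2-[(4R)-2,2,4-trimethyl-1,3-dioxolan-4-yl]ethyl}oxolan-2-one, via lithium enolate 16 (not isolated)
Conditions: LiN(iPr)2, THF, −78 °C; then 15, DMPU, −78 → −30 °C
Reagents that add atoms: iodide 15, ICC[C@]1(C)COC(C)(C)O1
Why: γ-Butyrolactone enolate alkylation (SN2): the electrophile approaches the planar enolate anti to the bulky oxolanyl group on C3, giving the 1,3-trans lactone, which is 1R.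

Step 11
Reactants: 17 (3R,5S)-5-[(2R,5S)-2-methyl-5-(prop-1-en-2-yl)oxolan-2-yl]-3-{2-[(4R)-2,2,4-trimethyl-1,3-dioxolan-4-yl]ethyl}oxolan-2-one
Product: 18 (3R,5S)-5-[(2R,5S)-5-(3-chloroprop-1-en-2-yl)-2-methyloxolan-2-yl]-3-{2-[(4R)-2,2,4-trimethyl-1,3-dioxolan-4-yl]ethyl}oxolan-2-one
Conditions: Ca(OCl)2, solid CO2, CH2Cl2/H2O, 0 °C
Reagents that add atoms: calcium hypochlorite, [Ca+2].[O-]Cl.[O-]Cl
Why: Ene-type allylic chlorination of an isopropenyl group with hypochlorous acid puts chlorine on the former methylene carbon (now C9) and moves the double bond to the former methyl carbon (now C19), so the two one-carbon branches of C8 exchange roles and the 2-substituted allyl chloride results.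

Step 12
Reactants: 18 (3R,5S)-5-[(2R,5S)-5-(3-chloroprop-1-en-2-yl)-2-methyloxolan-2-yl]-3-{2-[(4R)-2,2,4-trimethyl-1,3-dioxolan-4-yl]ethyl}oxolan-2-one
Product: 19 (3R,5S)-5-[(2R,5S)-5-(3-chloroprop-1-en-2-yl)-2-methyloxolan-2-yl]-3-[(3R)-3,4-dihydroxy-3-methylbutyl]oxolan-2-one
Conditions: AcOH/H2O (4:1), 40 °C
Reagents that add atoms: none
Why: Aqueous acid hydrolysis of the acetonide frees the C11/C12 diol; lactone, allylic chloride and oxolane should survive this mild acid.

Step 13
Reactants: 19 (3R,5S)-5-[(2R,5S)-5-(3-chloroprop-1-en-2-yl)-2-methyloxolan-2-yl]-3-[(3R)-3,4-dihydroxy-3-methylbutyl]oxolan-2-one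
Product: 20 (2R)-4-{(3R,5S)-5-[(2R,5S)-5-(3-chloroprop-1-en-2-yl)-2-methyloxolan-2-yl]-2-oxooxolan-3-yl}-2-hydroxy-2-methylbutanal
Conditions: Dess–Martin periodinane, CH2Cl2, rt
Reagents that add atoms: none
Why: Dess–Martin oxidation takes the primary C11 alcohol to the aldehyde, cannot oxidise the tertiary C12 hydroxyl and does not cleave the glycol; C12 is quaternary, so the aldehyde cannot epimerise.

Step 14
Reactants: 20 (2R)-4-{(3R,5S)-5-[(2R,5S)-5-(3-chloroprop-1-en-2-yl)-2-methyloxolan-2-yl]-2-oxooxolan-3-yl}-2-hydroxy-2-methylbutanal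
Product: 21 (2R)-4-{(3R,5S)-5-[(2R,5S)-5-(3-chloroprop-1-en-2-yl)-2-methyloxolan-2-yl]-2-oxooxolan-3-yl}-2-methyl-2-(triethylsilyloxy)butanal
Conditions: Et3SiOTf, 2,6-lutidine, CH2Cl2, −78 → 0 °C
Reagents that add atoms: triethylsilyl trifluoromethanesulfonate, CC[Si](CC)(CC)OS(=O)(=O)C(F)(F)F
Why: Silyl triflates silylate tertiary alcohols; the C12 oxygen must be blocked so that the later β-keto ester cannot close to a tetronic acid.

Step 15
Reactants: 22 allyl bromoacetate (prop-2-en-1-yl bromoacetate)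
Product: 24 allyl diazoacetate (prop-2-en-1-yl diazoacetate), via hydrazine adduct 23 (not isolated)
Conditions: TsNHNHTs, DBU, THF, 0 °C
Reagents that add atoms: N,N'-bis(4-methylbenzenesulfonyl)hydrazine, Cc1ccc(cc1)S(=O)(=O)NNS(=O)(=O)c1ccc(C)cc1
Why: The ditosylhydrazine method for diazoacetates: N-alkylation by the bromoacetate, then base-induced loss of two sulfinate ions gives the diazo ester.

Step 16
Reactants: 21 (2R)-4-{(3R,5S)-5-[(2R,5S)-5-(3-chloroprop-1-en-2-yl)-2-methyloxolan-2-yl]-2-oxooxolan-3-yl}-2-methyl-2-(triethylsilyloxy)butanal; 24 allyl diazoacetate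
Product: 25 prop-2-en-1-yl (4R)-6-{(3R,5S)-5-[(2R,5S)-5-(3-chloroprop-1-en-2-yl)-2-methyloxolan-2-yl]-2-oxooxolan-3-yl}-4-methyl-3-oxo-4-(triethylsilyloxy)hexanoate
Conditions: SnCl2 (10 mol %), CH2Cl2, rt
Reagents that add atoms: allyl diazoacetate 24, [N-]=[N+]=CC(=O)OCC=C
Why: Roskamp homologation: Lewis-acid-catalysed addition of the diazo ester to the aldehyde, 1,2-hydride shift and loss of N2 give the β-keto ester (C10 and the future C11 ketone) without strong base, so the γ-lactone is not touched.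

Step 17
Reactants: 25 prop-2-en-1-yl (4R)-6-{(3R,5S)-5-[(2R,5S)-5-(3-chloroprop-1-en-2-yl)-2-methyloxolan-2-yl]-2-oxooxolan-3-yl}-4-methyl-3-oxo-4-(triethylsilyloxy)hexanoate
Product: 26 macrocyclic allyl β-keto ester (14-membered ring C1–C14; 4,7-epoxy; 8(19)-methylidene; 11-oxo; 12-OSiEt3; 10-CO2-allyl; γ-lactone C15(=O)–O–C3; 1R,3S,4R,7S,12R; C10 epimers)
Conditions: Cs2CO3, CsI, MeCN, 60 °C, slow addition at high dilution
Reagents that add atoms: none
Why: Intramolecular C-alkylation of a soft β-keto ester enolate by an allylic halide is an established closure of 13- to 15-membered carbocycles, and SN2 and SN2′ attack on the 2-substituted allyl chloride give the same C9–C10 bond and C8 exo-methylene.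

Step 18
Reactants: 26 macrocyclic allyl β-keto ester
Product: 28 macrocyclic ketone (as 26 but C10 is CH2; 11-oxo; 12-OSiEt3; 1R,3S,4R,7S,12R), via keto acid 27 (not isolated)
Conditions: Pd(PPh3)4 (5 mol %), morpholine, THF, rt
Reagents that add atoms: none
Why: Tsuji deallylation: zerovalent palladium transfers the allyl group to morpholine and the β-keto acid decarboxylates at room temperature, leaving lactone, silyl ether and the allylic ether untouched.

Step 19
Reactants: 28 macrocyclic ketone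
Product: 29 macrocyclic 11R alcohol (11-OH; 12-OSiEt3; γ-lactone C15(=O)–O–C3; 1R,3S,4R,7S,11R,12R)
Conditions: (S)-1-methyl-3,3-diphenyltetrahydro-1H,3H-pyrrolo[1,2-c][1,3,2]oxazaborole [(S)-Me-CBS] (20 mol %), catecholborane, toluene, −78 → −40 °C
Reagents that add atoms: none
Why: Corey–Bakshi–Shibata reduction with quaternary C12 as the large group and C10H2 as the small one should give 11R with the (S)-catalyst under reagent control; catecholborane leaves lactone and alkene alone.

Step 20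
Reactants: 29 macrocyclic 11R alcohol
Product: 30 hydroxy methyl ketone (ring C1–C14; acetyl C15(=O)C17H3 on C1; 3-OH; 11-OH; 12-OSiEt3; 1R,3S,4R,7S,11R,12R)
Conditions: MeLi (3 equiv), THF, −78 °C; aq. NH4Cl at −78 °C
Reagents that add atoms: methyllithium, [Li]C
Why: Single addition of an organolithium to a γ-lactone: the tetrahedral lithium alkoxide persists at −78 °C and collapses on quench to the methyl ketone, which supplies C17 and frees the C3 hydroxyl.

Step 21
Reactants: 30 hydroxy methyl ketone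
Product: 31 diacetate methyl ketone (3-OAc; 11-OAc; 12-OSiEt3)
Conditions: Ac2O, 4-(dimethylamino)pyridine, pyridine, CH2Cl2, rt
Reagents that add atoms: acetic anhydride, CC(=O)OC(C)=O
Why: Nucleophile-catalysed acetylation esterifies the two secondary hydroxyls at C3 and C11, the final acetates of the target; the tertiary oxygen stays silylated.

Step 22
Reactants: 31 diacetate methyl ketone
Product: 33 enol triflate (C15(OTf)=C17H2 on C1; 3,11-diacetate; 12-OSiEt3), via potassium enolate 32 (not isolated)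
Conditions: KN(SiMe3)2, THF, −78 °C; PhNTf2, −78 → −40 °C
Reagents that add atoms: N-phenylbis(trifluoromethanesulfonimide), O=S(=O)(N(c1ccccc1)S(=O)(=O)C(F)(F)F)C(F)(F)F
Why: Kinetic deprotonation of a methyl ketone at the methyl group and O-triflation; ketones are deprotonated faster than acetates at −78 °C (as in steroidal keto acetates), and C1 is not enolised.

Step 23
Reactants: 33 enol triflate
Product: 34 hydroxy enol triflate (12-OH; 3,11-diacetate)
Conditions: HF·pyridine, pyridine, THF, 0 °C → rt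
Reagents that add atoms: none
Why: Buffered fluoride cleaves the tertiary triethylsilyl ether; acetates, enol triflate and the allylic ether are stable to it.

Step 24
Reactants: 34 hydroxy enol triflate
Product: 35 Granosolide B
Conditions: Pd(OAc)2 (10 mol %), Ph2P(CH2)3PPh2, CO (1 atm), iPr2NEt, DMF, 60 °C
Reagents that add atoms: carbon monoxide, [C-]#[O+]
Why: Carbonylative lactonisation of a hydroxy alkenyl triflate: oxidative addition, CO insertion and capture of the acylpalladium species by the C12 hydroxyl give the seven-membered α-methylene lactone, with C16 coming from CO and no stereocentre touched.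

**Compound list**

1 | (R)-linalool, (3R)-3,7-dimethylocta-1,6-dien-3-ol | C=C[C@@](O)(C)CCC=C(C)C | starting material
2 | (2E,6R)-2,6-dimethylocta-2,7-diene-1,6-diol | C=C[C@@](O)(C)CC/C=C(\C)CO | intermediate
3 | methyl chloroformate | COC(=O)Cl | starting material
4 | methyl (2E,6R)-6-hydroxy-2,6-dimethylocta-2,7-dien-1-yl carbonate | C=C[C@@](O)(C)CC/C=C(\C)COC(=O)OC | intermediate
5 | (2R,5S)-2-ethenyl-2-methyl-5-(prop-1-en-2-yl)oxolane | C=C[C@@]1(C)CC[C@H](O1)C(=C)C | intermediate
6 | 1-[(2R,5S)-2-methyl-5-(prop-1-en-2-yl)oxolan-2-yl]ethan-1-one | CC(=O)[C@@]1(C)CC[C@H](O1)C(=C)C | intermediate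
7 | ethyl bromoacetate | CCOC(=O)CBr | starting material
8 | lithium enolate of 6 (lithium 1-[(2R,5S)-2-methyl-5-(prop-1-en-2-yl)oxolan-2-yl]ethenolate) | [Li]OC(=C)[C@@]1(C)CC[C@H](O1)C(=C)C | intermediate
9 | ethyl 4-[(2R,5S)-2-methyl-5-(prop-1-en-2-yl)oxolan-2-yl]-4-oxobutanoate | CCOC(=O)CCC(=O)[C@@]1(C)CC[C@H](O1)C(=C)C | intermediate
10 | ethyl (4S)-4-hydroxy-4-[(2R,5S)-2-methyl-5-(prop-1-en-2-yl)oxolan-2-yl]butanoate | CCOC(=O)CC[C@H](O)[C@@]1(C)CC[C@H](O1)C(=C)C | intermediate
11 | (5S)-5-[(2R,5S)-2-methyl-5-(prop-1-en-2-yl)oxolan-2-yl]oxolan-2-one | O=C1CC[C@H](O1)[C@@]1(C)CC[C@H](O1)C(=C)C | intermediate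
12 | (R)-citramalic acid, (2R)-2-hydroxy-2-methylbutanedioic acid | O[C@](C(=O)O)(C)CC(=O)O | starting material
13 | (2R)-2-methylbutane-1,2,4-triol | O[C@](CO)(C)CCO | intermediate
14 | 2-[(4R)-2,2,4-trimethyl-1,3-dioxolan-4-yl]ethan-1-ol | OCC[C@]1(C)COC(C)(C)O1 | intermediate
15 | (4R)-4-(2-iodoethyl)-2,2,4-trimethyl-1,3-dioxolane | ICC[C@]1(C)COC(C)(C)O1 | intermediate
16 | lithium enolate of 11 | [Li]OC1=CC[C@H](O1)[C@@]2(C)CC[C@H](O2)C(=C)C | intermediate
17 | (3R,5S)-5-[(2R,5S)-2-methyl-5-(prop-1-en-2-yl)oxolan-2-yl]-3-{2-[(4R)-2,2,4-trimethyl-1,3-dioxolan-4-yl]ethyl}oxolan-2-one | O=C1O[C@@H](C[C@H]1CC[C@]2(C)COC(C)(C)O2)[C@@]3(C)CC[C@H](O3)C(=C)C | intermediate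
18 | (3R,5S)-5-[(2R,5S)-5-(3-chloroprop-1-en-2-yl)-2-methyloxolan-2-yl]-3-{2-[(4R)-2,2,4-trimethyl-1,3-dioxolan-4-yl]ethyl}oxolan-2-one | O=C1O[C@@H](C[C@H]1CC[C@]2(C)COC(C)(C)O2)[C@@]3(C)CC[C@H](O3)C(=C)CCl | intermediate
19 | (3R,5S)-5-[(2R,5S)-5-(3-chloroprop-1-en-2-yl)-2-methyloxolan-2-yl]-3-[(3R)-3,4-dihydroxy-3-methylbutyl]oxolan-2-one | O=C1O[C@@H](C[C@H]1CC[C@@](C)(O)CO)[C@@]2(C)CC[C@H](O2)C(=C)CCl | intermediate
20 | (2R)-4-{(3R,5S)-5-[(2R,5S)-5-(3-chloroprop-1-en-2-yl)-2-methyloxolan-2-yl]-2-oxooxolan-3-yl}-2-hydroxy-2-methylbutanal | O=C1O[C@@H](C[C@H]1CC[C@@](C)(O)C=O)[C@@]2(C)CC[C@H](O2)C(=C)CCl | intermediate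
21 | (2R)-4-{(3R,5S)-5-[(2R,5S)-5-(3-chloroprop-1-en-2-yl)-2-methyloxolan-2-yl]-2-oxooxolan-3-yl}-2-methyl-2-(triethylsilyloxy)butanal | O=C1O[C@@H](C[C@H]1CC[C@@](C)(O[Si](CC)(CC)CC)C=O)[C@@]2(C)CC[C@H](O2)C(=C)CCl | intermediate
22 | allyl bromoacetate (prop-2-en-1-yl bromoacetate) | BrCC(=O)OCC=C | starting material
23 | prop-2-en-1-yl 2-[1,2-bis(4-methylbenzenesulfonyl)hydrazin-1-yl]acetate | Cc1ccc(cc1)S(=O)(=O)NN(CC(=O)OCC=C)S(=O)(=O)c1ccc(C)cc1 | intermediate
24 | allyl diazoacetate (prop-2-en-1-yl diazoacetate) | [N-]=[N+]=CC(=O)OCC=C | intermediate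
25 | prop-2-en-1-yl (4R)-6-{(3R,5S)-5-[(2R,5S)-5-(3-chloroprop-1-en-2-yl)-2-methyloxolan-2-yl]-2-oxooxolan-3-yl}-4-methyl-3-oxo-4-(triethylsilyloxy)hexanoate | O=C1O[C@@H](C[C@H]1CC[C@@](C)(O[Si](CC)(CC)CC)C(=O)CC(=O)OCC=C)[C@@]2(C)CC[C@H](O2)C(=C)CCl | intermediate
26 | macrocyclic allyl β-keto ester: ring C1–C14 with 4,7-epoxy bridge, 8(19)-methylidene, 11-oxo, 12-methyl, 12-OSiEt3, allyloxycarbonyl on C10 (both epimers), γ-lactone C15(=O)–O–C3 across C1/C3; 1R,3S,4R,7S,12R | O=C1O[C@H]2C[C@H]1CC[C@@](C)(O[Si](CC)(CC)CC)C(=O)C(C(=O)OCC=C)CC(=C)[C@@H]3CC[C@@]2(C)O3 | intermediate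
27 | β-keto acid of 26 (CO2H on C10) | O=C1O[C@H]2C[C@H]1CC[C@@](C)(O[Si](CC)(CC)CC)C(=O)C(C(=O)O)CC(=C)[C@@H]3CC[C@@]2(C)O3 | intermediate
28 | macrocyclic ketone: as 26 with C10H2; 11-oxo, 12-OSiEt3, γ-lactone C15(=O)–O–C3; 1R,3S,4R,7S,12R | O=C1O[C@H]2C[C@H]1CC[C@@](C)(O[Si](CC)(CC)CC)C(=O)CCC(=C)[C@@H]3CC[C@@]2(C)O3 | intermediate
29 | macrocyclic alcohol: 11-OH, 12-OSiEt3, γ-lactone C15(=O)–O–C3; 1R,3S,4R,7S,11R,12R | O=C1O[C@H]2C[C@H]1CC[C@@](C)(O[Si](CC)(CC)CC)[C@H](O)CCC(=C)[C@@H]3CC[C@@]2(C)O3 | intermediate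
30 | hydroxy methyl ketone: ring C1–C14, 4,7-epoxy, 8(19)-methylidene, acetyl (C15, C17) on C1, 3-OH, 11-OH, 12-OSiEt3; 1R,3S,4R,7S,11R,12R | CC(=O)[C@H]1C[C@H](O)[C@@]2(C)CC[C@H](O2)C(=C)CC[C@@H](O)[C@](C)(O[Si](CC)(CC)CC)CC1 | intermediate
31 | diacetate methyl ketone: as 30 with 3-OAc and 11-OAc | CC(=O)[C@H]1C[C@H](OC(C)=O)[C@@]2(C)CC[C@H](O2)C(=C)CC[C@@H](OC(C)=O)[C@](C)(O[Si](CC)(CC)CC)CC1 | intermediate
32 | potassium enolate of 31 (C15(OK)=C17H2) | [K]OC(=C)[C@H]1C[C@H](OC(C)=O)[C@@]2(C)CC[C@H](O2)C(=C)CC[C@@H](OC(C)=O)[C@](C)(O[Si](CC)(CC)CC)CC1 | intermediate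
33 | enol triflate: C15(OSO2CF3)=C17H2 on C1, 3,11-diacetate, 12-OSiEt3 | C=C(OS(=O)(=O)C(F)(F)F)[C@H]1C[C@H](OC(C)=O)[C@@]2(C)CC[C@H](O2)C(=C)CC[C@@H](OC(C)=O)[C@](C)(O[Si](CC)(CC)CC)CC1 | intermediate
34 | hydroxy enol triflate: as 33 with 12-OH | C=C(OS(=O)(=O)C(F)(F)F)[C@H]1C[C@H](OC(C)=O)[C@@]2(C)CC[C@H](O2)C(=C)CC[C@@H](OC(C)=O)[C@](C)(O)CC1 | intermediate
35 | Granosolide B, (1R,3S,4R,7S,11R,12R)-3,11-diacetoxy-4,7-epoxycembra-8(19),15(17)-dien-16,12-olide | C=C1C(=O)O[C@]2(C)CC[C@@H]1C[C@H](OC(C)=O)[C@@]1(C)CC[C@H](O1)C(=C)CC[C@H]2OC(C)=O | target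

**Step count and risks**

Total step count: 24. Longest linear sequence: 20 steps, from (R)-linalool through steps 1–6, 10–14 and 16–24.

The three steps most likely to fail:

1. Step 24. The acylpalladium intermediate may be captured too slowly by the hindered tertiary C12 hydroxyl across a seven-membered ring, so that reduction, hydrolysis to the acid or intermolecular esters take over. The fallback sets out from 33 and comes back at 35, separating carbonylation from ring closure. Alkoxycarbonylation of 33 with 2-(trimethylsilyl)ethanol (Pd(OAc)2, Ph2P(CH2)3PPh2, CO, Et3N, DMF) should give the 2-(trimethylsilyl)ethyl acrylate F1. Buffered Bu4NF would remove both silicon groups to give the hydroxy acid F2. Yamaguchi lactonisation (2,4,6-trichlorobenzoyl chloride, Et3N; then 4-(dimethylamino)pyridine, toluene, high dilution, 80 °C) would close the lactone to 35.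

2. Step 17. Intermolecular alkylation (oligomers) or O-alkylation may outrun the 14-membered C-alkylation. The fallback sets out from 21 and comes back at 28, closing the same bond through a palladium π-allyl. Roskamp homologation of 21 with ethyl diazoacetate (SnCl2) should give the ethyl β-keto ester F3. Tsuji–Trost macrocyclisation (NaH, then Pd(PPh3)4 and Ph2P(CH2)2PPh2, THF, high dilution, 60 °C) would give the macrocyclic ethyl ester F4; the ethyl ester is not ionised by zerovalent palladium. Krapcho dealkoxycarbonylation (LiCl, wet DMSO, 130 °C) would return ketone 28.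

3. Step 4. Oxygen may be delivered to the terminal carbon (aldehyde) or the hindered vinyl group may react sluggishly. The fallback sets out from 5 and comes back at 6, masking the competing alkene and hydrating by hydrogen-atom transfer. mCPBA (1 equiv, NaHCO3, CH2Cl2, 0 °C) should epoxidise the more electron-rich isopropenyl group to the epoxide F5. Mukaiyama hydration of the remaining vinyl group (Co(acac)2, PhSiH3, O2, i-PrOH) would place the hydroxyl on C3 (Markovnikov through the secondary radical) to give the epoxy carbinol F6. Zn/NaI in AcOH would deoxygenate the epoxide to the alkenyl carbinol F7. Dess–Martin oxidation of F7 would give ketone 6.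

**Further compounds**

F1 | step 24 | 2-(trimethylsilyl)ethyl acrylate: C15(=C17H2)–C16(=O)OCH2CH2SiMe3 on C1, 3,11-diacetate, 12-OSiEt3; 1R,3S,4R,7S,11R,12R | C=C(C(=O)OCC[Si](C)(C)C)[C@H]1C[C@H](OC(C)=O)[C@@]2(C)CC[C@H](O2)C(=C)CC[C@@H](OC(C)=O)[C@](C)(O[Si](CC)(CC)CC)CC1
F2 | step 24 | hydroxy acid: C15(=C17H2)–C16O2H on C1, 3,11-diacetate, 12-OH | C=C(C(=O)O)[C@H]1C[C@H](OC(C)=O)[C@@]2(C)CC[C@H](O2)C(=C)CC[C@@H](OC(C)=O)[C@](C)(O)CC1
F3 | step 17 | ethyl (4R)-6-{(3R,5S)-5-[(2R,5S)-5-(3-chloroprop-1-en-2-yl)-2-methyloxolan-2-yl]-2-oxooxolan-3-yl}-4-methyl-3-oxo-4-(triethylsilyloxy)hexanoate | O=C1O[C@@H](C[C@H]1CC[C@@](C)(O[Si](CC)(CC)CC)C(=O)CC(=O)OCC)[C@@]2(C)CC[C@H](O2)C(=C)CCl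
F4 | step 17 | macrocyclic ethyl β-keto ester: as 26 with ethoxycarbonyl on C10 (both epimers) | O=C1O[C@H]2C[C@H]1CC[C@@](C)(O[Si](CC)(CC)CC)C(=O)C(C(=O)OCC)CC(=C)[C@@H]3CC[C@@]2(C)O3
F5 | step 4 | (2R,5S)-2-ethenyl-2-methyl-5-(2-methyloxiran-2-yl)oxolane (both oxirane epimers) | C=C[C@@]1(C)CC[C@H](O1)C1(C)CO1
F6 | step 4 | 1-[(2R,5S)-2-methyl-5-(2-methyloxiran-2-yl)oxolan-2-yl]ethan-1-ol (carbinol and oxirane epimers) | CC(O)[C@@]1(C)CC[C@H](O1)C1(C)CO1
F7 | step 4 | 1-[(2R,5S)-2-methyl-5-(prop-1-en-2-yl)oxolan-2-yl]ethan-1-ol (both carbinol epimers) | CC(O)[C@@]1(C)CC[C@H](O1)C(=C)C
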